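## Analysis of the target

The target 31 is a linear heptamer of seven benzene rings joined by six diaryl ether oxygens, with eighteen free phenolic hydroxyls and no stereocentre. Lettered from the 2,4,6-trihydroxyphenyl end, ring A is bound through the carbon between two of its hydroxyls, and rings B, D and F are 3,5-dihydroxy-1,4-phenylenedioxy units in which C1, flanked by two hydrogens, takes the oxygen from the preceding ring and C4, between the two hydroxylated carbons, carries the oxygen to the next ring. Rings C and E are 3,4,5-trihydroxy-1,2-phenylenedioxy units (C1 oxygen from the preceding ring, C2 oxygen to the next ring, C6–H), and ring G is 3,4,5-trihydroxyphenyl. The pyrogallol and phloroglucinol units are oxidised easily, so every hydroxyl is kept as a methyl ether until the last step. The difficulty is crowding and sameness: every ether oxygen has at least two ortho substituents, the B–O–C and D–O–E junctions have three, and the rings differ too little for late selective chemistry. The strategy rests on ring E, whose C1 to C5 are five contiguous oxygenated carbons and whose C6 bears the only hydrogen. C2 to C5 map onto the four carbons of a squarate and C1–C6 onto a 1-aryloxyvinyl unit that already carries the ring D oxygen, so the crowded D–O–E ether is made at an sp carbon and ring E is then grown around it.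

## Retrosynthetic reasoning

**31 from 30.** The eighteen O–CH3 bonds are cut last. Methyl ethers survive every earlier condition (base, copper, organolithium, heat), and one Lewis-acid step removes them all without touching the diaryl ethers.

**30 from 26 and 29.** The bond between the ring E C2 oxygen and ring F C1 is cut. Ring F C1 has no ortho substituent, so the crowded phenol 26 meets an unhindered aryl bromide, and the FG half arrives in one piece. Bromide 29 is cut at the oxygen to ring G C1, giving bromophenol 27 and boronic acid 28; an oxidative copper coupling at room temperature leaves the aryl bromide untouched.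

**26 from 24 through 25.** The ring E oxygens at C2 and C5 must be told apart: C5 ends as a hydroxyl, C2 as the ether to ring F. In 24 they differ by origin, not by sterics: C2 keeps the silyl ether of the carbinol and C5 is the free phenol born from the ketene. Methylation of C5 to 25 and desilylation of C2 to 26 need no selectivity.

**24 from 21 (key disconnection).** Ring E is opened at C5–C6 and folded back to cyclobutenone 21. In the forward sense, heat opens the four-membered ring to dienylketene 22, and electrocyclisation joins the ketene carbon to the vinyl CH2. The two squarate methoxy carbons become C3 and C4, the carbinol carbon C2, the carbonyl carbon C5, the enol ether carbon C1 and the CH2 C6. All five oxygens and the D–O–E ether emerge in place.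

**21 from 17 and 18 through 20.** The ring E C1–C2 bond is cut between the enol ether carbon and the carbinol carbon. Forward, vinyllithium 19, made from stannane 17, adds once to one of the two equivalent carbonyls of squarate 18, and the carbinol 20 is silylated to 21.

**17 from 13 through 14 and 16.** The bond from the ring D oxygen to ring E C1 is traced back to an alkyne. The doubly flanked phenoxide of 13 adds to a linear two-carbon electrophile, which has no steric demand, to give 14. Elimination gives ethynyl ether 16, and hydrostannylation places tin on the oxygen-bearing carbon.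

**13 from 1, 2 and 7 (7 from 6).** The tetramer is cut at each ether oxygen, in every case on the side of the ring that carries a para or ortho aldehyde. Each forward cycle joins the growing phenol to an aldehyde-activated aryl bromide and then turns the aldehyde into the next phenol by Dakin oxidation, exactly where the next ether oxygen is needed. Phenol 1 is ring A, bromoaldehyde 2 serves for rings B and D, and bromoaldehyde 7, made from 6 by formylation, serves for ring C. The only three-ortho junction made by arylation (B–O–C) is placed early, at the trimer stage, where material is cheap.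

## Alternatives that were turned down

Alternative 1: ring D as a ruthenium-activated hub. The disconnection cuts both ring D ether bonds. The hub is the complex A2, [CpRu(η6-2,5-dichloro-1,3-dimethoxybenzene)]PF6. Forward, A2 would be substituted first at its unflanked chlorine by the phenoxide of 10, and then at the chlorine between its two methoxy groups by the EFG trimer phenol A3. This would give the ruthenium-bound permethylated heptamer A1, and photolysis would release 30.
- For it: it is more convergent than the chosen route (two trimers and a one-ring hub, shorter longest linear sequence), needs no tin, and substitution on a cationic arene complex such as A2 runs near room temperature.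
- Against it: the second substitution is the three-ortho D–O–E junction, attempted on a complex already made electron-richer by the first aryloxy group, with a trimer-sized nucleophile. Demethylation of the complexed methoxy groups by phenoxide and incomplete second substitution are the expected failure paths, and they occur at the most valuable point of the synthesis. Ruthenium is stoichiometric, and A3 needs its own multi-step synthesis.
- Comparison: the chosen route loses on convergence but forms D–O–E without any substitution at a flanked aromatic carbon, and its risk sits in a unimolecular step.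

Alternative 2: ring D built by a double Claisen condensation. The disconnection cuts C2–C3 and C5–C6 of ring D. Forward, the dienolate of the glutaconate A5, derived from 10, would be acylated twice by the aryloxymalonate A6, derived from A3, to give A4, a heptamer whose ring D carries two ester groups and two free hydroxyls.
- For it: like the chosen strategy, it attaches both ring D oxygens before the ring exists and so avoids hindered arylation at ring D. On this point it is equal, and it is more convergent.
- Against it: A6 has a C–H more acidic than that of A5, so proton transfer would turn the intended electrophile into an unreactive enolate and quench the dienolate. Even if ring closure occurred, A4 carries two carbons the target lacks; ester hydrolysis, double decarboxylation next to four ortho substituents and two hindered O-methylations would follow.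
- Comparison: the chosen ring expansion is unimolecular, driven by aromatisation, and every atom of the new ring stays in the product.

Alternative 3: biomimetic closure of ring A. The disconnection cuts one C–C bond of ring A. Forward, the methyl ketone enolate of the triketide ester A8 would attack its ester carbonyl to give A7, with ring A as a free triol.
- For it: it mirrors the biosynthesis and delivers ring A without demethylation, which the chosen route cannot do.
- Against it: ring A is the easiest ring of the molecule, since 1 is a simple phenol and its ether to ring B has only two ortho substituents. The step would spend its effort where there is no problem and leave both three-ortho junctions to conventional arylation. A8 also presupposes that rings B to G are already assembled and that the ring B oxygen has been alkylated at the central carbon of a tricarbonyl chain, and the cyclisation of A8 competes with pyrone formation by O-acylation.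
- Comparison: the chosen strategy puts its key step on a junction that is hard to make by arylation.

Key step: step 13

## Remarks before the steps

Assumption: ring B carries the ring A oxygen on its unflanked C1 and the ring C oxygen on C4 between the two oxygenated carbons, as the target structure requires. The tetramer phenol, the ring-expansion precursor (carried as its silyl ether) and the pentamer are built and drawn in that orientation.

Shorthand: Ar = 4-{6-[2,6-dimethoxy-4-(2,4,6-trimethoxyphenoxy)phenoxy]-2,3,4-trimethoxyphenoxy}-2,6-dimethoxyphenyl (the ABCD tetramer bound through ring D C4).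

## Route

Step 1
Reactants: 1 2,4,6-trimethoxyphenol; 2 4-bromo-2,6-dimethoxybenzaldehyde
Product: 3 2,6-dimethoxy-4-(2,4,6-trimethoxyphenoxy)benzaldehyde (AB aldehyde)
Conditions: CuI (10 mol%), picolinic acid (20 mol%), K3PO4, DMSO, 90 °C, argon
Reagents that add atoms: none
Why: Ullmann-type diaryl ether synthesis; the bromide has no ortho substituent and is activated by the para aldehyde, and the picolinic acid system is suited to phenols with two ortho substituents.

Step 2
Reactants: 3 AB aldehyde
Product: 5 2,6-dimethoxy-4-(2,4,6-trimethoxyphenoxy)phenol (AB phenol), via AB aryl formate 4 (not isolated)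
Conditions: mCPBA, CH2Cl2, 0 °C to rt; aq. NaHCO3 wash; then Et3N (cat.), MeOH, rt
Reagents that add atoms: mCPBA (3-chloroperoxybenzoic acid), O=C(OO)c1cccc(Cl)c1
Why: Dakin-type Baeyer–Villiger oxidation; the aryl group with two ortho methoxy and one para aryloxy donors migrates in preference to hydrogen, and the formate is cleaved by methanolysis.

Step 3
Reactants: 6 5-bromo-1,2,3-trimethoxybenzene
Product: 7 6-bromo-2,3,4-trimethoxybenzaldehyde
Conditions: Cl2CHOMe, TiCl4, CH2Cl2, 0 °C; then H2O
Reagents that add atoms: dichloromethyl methyl ether, COC(Cl)Cl; water, O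
Why: Rieche formylation; the two free ring positions of 6 are equivalent (ortho to one methoxy, para to another), so only one aldehyde can form.

Step 4
Reactants: 5 AB phenol; 7 6-bromo-2,3,4-trimethoxybenzaldehyde
Product: 8 6-[2,6-dimethoxy-4-(2,4,6-trimethoxyphenoxy)phenoxy]-2,3,4-trimethoxybenzaldehyde (ABC aldehyde)
Conditions: CuI (20 mol%), picolinic acid (40 mol%), K3PO4, DMSO, 110 °C, argon
Reagents that add atoms: none
Why: Ullmann-type coupling forming the B–O–C junction; the ortho aldehyde activates the C–Br bond and can chelate copper, which should offset the three ortho substituents around the new ether.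

Step 5
Reactants: 8 ABC aldehyde
Product: 10 6-[2,6-dimethoxy-4-(2,4,6-trimethoxyphenoxy)phenoxy]-2,3,4-trimethoxyphenol (ABC phenol; hydroxyl on ring C C2), via ABC aryl formate 9 (not isolated)
Conditions: mCPBA, CH2Cl2, 0 °C to rt; aq. NaHCO3 wash; then Et3N (cat.), MeOH, rt
Reagents that add atoms: mCPBA (3-chloroperoxybenzoic acid), O=C(OO)c1cccc(Cl)c1
Why: Dakin-type Baeyer–Villiger oxidation; the ortho aryloxy, ortho methoxy and para methoxy groups make aryl migration fast, and the peracid is used in slight excess at low temperature to spare the electron-rich rings.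

Step 6
Reactants: 10 ABC phenol; 2 4-bromo-2,6-dimethoxybenzaldehyde
Product: 11 4-{6-[2,6-dimethoxy-4-(2,4,6-trimethoxyphenoxy)phenoxy]-2,3,4-trimethoxyphenoxy}-2,6-dimethoxybenzaldehyde (ABCD aldehyde ArCHO)
Conditions: CuI (20 mol%), picolinic acid (40 mol%), K3PO4, DMSO, 100 °C, argon
Reagents that add atoms: none
Why: Ullmann-type coupling of a phenol with two ortho substituents with the unhindered, aldehyde-activated bromide already used in step 1.

Step 7
Reactants: 11 ABCD aldehyde
Product: 13 4-{6-[2,6-dimethoxy-4-(2,4,6-trimethoxyphenoxy)phenoxy]-2,3,4-trimethoxyphenoxy}-2,6-dimethoxyphenol (ABCD phenol ArOH), via ABCD aryl formate 12 (not isolated)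
Conditions: mCPBA, CH2Cl2, 0 °C to rt; aq. NaHCO3 wash; then Et3N (cat.), MeOH, rt
Reagents that add atoms: mCPBA (3-chloroperoxybenzoic acid), O=C(OO)c1cccc(Cl)c1
Why: Dakin-type Baeyer–Villiger oxidation of a 2,6-dimethoxy-4-aryloxybenzaldehyde, the most favourable substitution pattern for aryl migration.

Step 8
Reactants: 13 ABCD phenol
Product: 14 (E)-1,2-dichlorovinyl ether ArO–C(Cl)=CHCl
Conditions: KH (1.5 equiv), THF, 0 °C; Cl2C=CHCl, rt to 50 °C
Reagents that add atoms: trichloroethene, ClC=C(Cl)Cl
Why: Phenoxide addition to dichloroacetylene generated in the flask from trichloroethene; the electrophile is linear, so the two ortho methoxy groups of ring D do not hinder the attack, and anti addition gives the (E) isomer.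

Step 9
Reactants: 14 dichlorovinyl ether
Product: 16 ethynyl ether ArO–C≡CH, via lithium aryloxyacetylide 15 (not isolated)
Conditions: n-BuLi (2.2 equiv), THF, −78 °C; then aq. NH4Cl, −78 °C
Reagents that add atoms: none
Why: Base-induced elimination to the chloroalkyne followed by chlorine–lithium exchange, the standard route from dichlorovinyl ethers to ynol ethers; at −78 °C these steps should outrun ring lithiation next to the methoxy groups.

Step 10
Reactants: 16 ethynyl ether
Product: 17 tributyl[1-(ArO)vinyl]stannane
Conditions: Bu3SnH, Pd(PPh3)4 (3 mol%), THF, 0 °C to rt; chromatography on Et3N-treated silica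
Reagents that add atoms: tributyltin hydride, CCCC[SnH](CCCC)CCCC
Why: Zerovalent-palladium-catalysed syn hydrostannylation of a 1-oxyalkyne, which places tin on the oxygen-bearing carbon; the terminal carbon becomes the CH2 of the enol ether.

Step 11
Reactants: 17 vinylstannane; 18 dimethyl squarate (3,4-dimethoxycyclobut-3-ene-1,2-dione)
Product: 20 racemic 4-hydroxy-2,3-dimethoxy-4-[1-(ArO)vinyl]cyclobut-2-en-1-one, via 1-aryloxyvinyllithium 19 (not isolated)
Conditions: n-BuLi (1.05 equiv), THF, −78 °C; then 18 (1.3 equiv), THF, −78 °C; aq. NH4Cl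
Reagents that add atoms: none
Why: Tin–lithium exchange and 1,2-addition of the 1-oxyvinyllithium to one of the two equivalent squarate carbonyls, the usual entry to 4-alkenyl-4-hydroxycyclobutenones; the carbinol carbon forms as a racemate and is erased in step 13.

Step 12
Reactants: 20 carbinol
Product: 21 racemic 4-(tert-butyldimethylsilyloxy)-2,3-dimethoxy-4-[1-(ArO)vinyl]cyclobut-2-en-1-one
Conditions: TBSOTf, 2,6-lutidine, CH2Cl2, −78 to 0 °C
Reagents that add atoms: tert-butyldimethylsilyl trifluoromethanesulfonate, CC(C)(C)[Si](C)(C)OS(=O)(=O)C(F)(F)F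
Why: Silylation of a tertiary alcohol with a silyl triflate under buffered conditions that spare the enol ether; the silyl group marks the future ring E C2 oxygen.

Step 13
Reactants: 21 silyl-protected cyclobutenone
Product: 24 4-(tert-butyldimethylsilyloxy)-2,3-dimethoxy-5-(ArO)phenol (ABCDE pentamer; ring E C5 hydroxyl free; C2 silyl ether), via dienylketene 22 (not isolated), via cyclohexadienone 23 (not isolated)
Conditions: p-xylene (0.01 M, degassed), 138 °C, argon
Reagents that add atoms: none
Why: Heat opens the cyclobutenone by 4π conrotatory cleavage of the C1–C4 bond to the (Z)-dienylketene 22; the silyloxy donor on C4 turns outward, as oxygen donors do, which places the 1-aryloxyvinyl group next to the ketene. A thermal disrotatory 6π electrocyclisation of the triene that includes the ketene C=C then joins the ketene carbon to the unsubstituted vinyl CH2, forming the ring E C5–C6 bond and the six-membered cyclohexadienone 23, which enolises to the aromatic phenol 24. The closest known reaction type is the Moore ring expansion of squarate-derived 4-alkenyl-4-oxycyclobutenones, including 4-(1-alkoxyvinyl) cases. The squarate methoxy carbons become C3 and C4, the carbinol carbon C2 (silyl ether kept), the ketene carbon C5 (free hydroxyl), the enol ether carbon C1 and the CH2 C6. No stereocentre is formed and the racemic carbinol centre disappears. The step needs outward rotation of the C4 oxygen and closure faster than ketene dimerisation or trapping; the oxygen donor on C4, the unhindered CH2 terminus, high dilution and degassed solvent secure this. The silyl ether also closes off lactonisation, which a free hydroxyl rotating inward could undergo, and delivers the two ring E oxygens already differentiated.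

Step 14
Reactants: 24 pentamer phenol
Product: 25 1-(ArO)-2-(tert-butyldimethylsilyloxy)-3,4,5-trimethoxybenzene (ring E numbering)
Conditions: MeI, K2CO3, acetone, 40 °C, argon
Reagents that add atoms: iodomethane, CI
Why: Williamson methylation of the only free phenol (ring E C5, one ortho hydrogen); the silyl ether at C2 is shielded by two ortho substituents and should survive carbonate in acetone.

Step 15
Reactants: 25 silyl ether
Product: 26 6-(ArO)-2,3,4-trimethoxyphenol (ABCDE phenol; hydroxyl on ring E C2)
Conditions: TBAF, AcOH, THF, 0 °C, argon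
Reagents that add atoms: none
Why: Fluoride cleavage of an aryl silyl ether; acetic acid buffering keeps the electron-rich phenoxide from air oxidation.

Step 16
Reactants: 27 4-bromo-2,6-dimethoxyphenol; 28 (3,4,5-trimethoxyphenyl)boronic acid
Product: 29 5-(4-bromo-2,6-dimethoxyphenoxy)-1,2,3-trimethoxybenzene (FG bromide)
Conditions: Cu(OAc)2 (1 equiv), pyridine, 4 Å MS, CH2Cl2, O2 (1 atm), rt
Reagents that add atoms: none
Why: Chan–Lam coupling, which accepts phenols with two ortho substituents when the boronic acid is unhindered; the aryl bromide is inert to divalent copper at room temperature, and oxygen is the terminal oxidant that returns the copper to its divalent state.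

Step 17
Reactants: 26 ABCDE phenol; 29 FG bromide
Product: 30 octadeca-O-methyl ether of the target (permethylated heptamer)
Conditions: CuI (20 mol%), picolinic acid (40 mol%), K3PO4, DMSO, 110 °C, argon
Reagents that add atoms: none
Why: Ullmann-type coupling of a phenol with two ortho substituents with a bromide that has none; every other group is an aryl methyl ether or diaryl ether, inert to base and copper.

Step 18
Reactants: 30 permethylated heptamer
Product: 31 target heptamer (CNP0292517.0)
Conditions: BBr3 (excess), CH2Cl2, −78 °C to rt; then H2O, 0 °C; reversed-phase purification under argon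
Reagents that add atoms: none
Why: Lewis-acid cleavage of all eighteen aryl methyl ethers by bromide attack at methyl; diaryl ether bonds are not cleaved by BBr3.

## Compound list

1 | 2,4,6-trimethoxyphenol | COc1cc(OC)c(O)c(OC)c1 | starting material
2 | 4-bromo-2,6-dimethoxybenzaldehyde | COc1cc(Br)cc(OC)c1C=O | starting material
3 | 2,6-dimethoxy-4-(2,4,6-trimethoxyphenoxy)benzaldehyde (AB aldehyde) | COc1cc(OC)c(Oc2cc(OC)c(C=O)c(OC)c2)c(OC)c1 | intermediate
4 | 2,6-dimethoxy-4-(2,4,6-trimethoxyphenoxy)phenyl formate | COc1cc(OC)c(Oc2cc(OC)c(OC=O)c(OC)c2)c(OC)c1 | intermediate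
5 | 2,6-dimethoxy-4-(2,4,6-trimethoxyphenoxy)phenol (AB phenol) | COc1cc(OC)c(Oc2cc(OC)c(O)c(OC)c2)c(OC)c1 | intermediate
6 | 5-bromo-1,2,3-trimethoxybenzene | COc1cc(Br)cc(OC)c1OC | starting material
7 | 6-bromo-2,3,4-trimethoxybenzaldehyde | COc1cc(Br)c(C=O)c(OC)c1OC | intermediate
8 | 6-[2,6-dimethoxy-4-(2,4,6-trimethoxyphenoxy)phenoxy]-2,3,4-trimethoxybenzaldehyde (ABC aldehyde) | COc1cc(OC)c(Oc2cc(OC)c(Oc3cc(OC)c(OC)c(OC)c3C=O)c(OC)c2)c(OC)c1 | intermediate
9 | 6-[2,6-dimethoxy-4-(2,4,6-trimethoxyphenoxy)phenoxy]-2,3,4-trimethoxyphenyl formate | COc1cc(OC)c(Oc2cc(OC)c(Oc3cc(OC)c(OC)c(OC)c3OC=O)c(OC)c2)c(OC)c1 | intermediate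
10 | 6-[2,6-dimethoxy-4-(2,4,6-trimethoxyphenoxy)phenoxy]-2,3,4-trimethoxyphenol (ABC phenol) | COc1cc(OC)c(Oc2cc(OC)c(Oc3cc(OC)c(OC)c(OC)c3O)c(OC)c2)c(OC)c1 | intermediate
11 | ABCD aldehyde, ArCHO | COc1cc(OC)c(Oc2cc(OC)c(Oc3cc(OC)c(OC)c(OC)c3Oc3cc(OC)c(C=O)c(OC)c3)c(OC)c2)c(OC)c1 | intermediate
12 | ABCD aryl formate, ArOCHO | COc1cc(OC)c(Oc2cc(OC)c(Oc3cc(OC)c(OC)c(OC)c3Oc3cc(OC)c(OC=O)c(OC)c3)c(OC)c2)c(OC)c1 | intermediate
13 | ABCD phenol, ArOH | COc1cc(OC)c(Oc2cc(OC)c(Oc3cc(OC)c(OC)c(OC)c3Oc3cc(OC)c(O)c(OC)c3)c(OC)c2)c(OC)c1 | intermediate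
14 | (E)-1,2-dichlorovinyl ether of 13 | COc1cc(OC)c(Oc2cc(OC)c(Oc3cc(OC)c(OC)c(OC)c3Oc3cc(OC)c(O/C(Cl)=C\Cl)c(OC)c3)c(OC)c2)c(OC)c1 | intermediate
15 | lithium (ArO)acetylide | COc1cc(OC)c(Oc2cc(OC)c(Oc3cc(OC)c(OC)c(OC)c3Oc3cc(OC)c(OC#C[Li])c(OC)c3)c(OC)c2)c(OC)c1 | intermediate
16 | ethynyl ether of 13 | COc1cc(OC)c(Oc2cc(OC)c(Oc3cc(OC)c(OC)c(OC)c3Oc3cc(OC)c(OC#C)c(OC)c3)c(OC)c2)c(OC)c1 | intermediate
17 | tributyl[1-(ArO)vinyl]stannane | COc1cc(OC)c(Oc2cc(OC)c(Oc3cc(OC)c(OC)c(OC)c3Oc3cc(OC)c(OC(=C)[Sn](CCCC)(CCCC)CCCC)c(OC)c3)c(OC)c2)c(OC)c1 | intermediate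
18 | dimethyl squarate | COC1=C(OC)C(=O)C1=O | starting material
19 | 1-(ArO)vinyllithium | COc1cc(OC)c(Oc2cc(OC)c(Oc3cc(OC)c(OC)c(OC)c3Oc3cc(OC)c(OC([Li])=C)c(OC)c3)c(OC)c2)c(OC)c1 | intermediate
20 | racemic 4-hydroxy-2,3-dimethoxy-4-[1-(ArO)vinyl]cyclobut-2-en-1-one | COc1cc(OC)c(Oc2cc(OC)c(Oc3cc(OC)c(OC)c(OC)c3Oc3cc(OC)c(OC(=C)C4(O)C(OC)=C(OC)C4=O)c(OC)c3)c(OC)c2)c(OC)c1 | intermediate
21 | racemic 4-(tert-butyldimethylsilyloxy)-2,3-dimethoxy-4-[1-(ArO)vinyl]cyclobut-2-en-1-one | COc1cc(OC)c(Oc2cc(OC)c(Oc3cc(OC)c(OC)c(OC)c3Oc3cc(OC)c(OC(=C)C4(O[Si](C)(C)C(C)(C)C)C(OC)=C(OC)C4=O)c(OC)c3)c(OC)c2)c(OC)c1 | intermediate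
22 | (3Z)-4-(tert-butyldimethylsilyloxy)-2,3-dimethoxy-5-(ArO)hexa-1,3,5-trien-1-one (dienylketene) | COc1cc(OC)c(Oc2cc(OC)c(Oc3cc(OC)c(OC)c(OC)c3Oc3cc(OC)c(OC(=C)/C(O[Si](C)(C)C(C)(C)C)=C(OC)\C(OC)=C=O)c(OC)c3)c(OC)c2)c(OC)c1 | intermediate
23 | 4-(tert-butyldimethylsilyloxy)-2,3-dimethoxy-5-(ArO)cyclohexa-2,4-dien-1-one | COc1cc(OC)c(Oc2cc(OC)c(Oc3cc(OC)c(OC)c(OC)c3Oc3cc(OC)c(OC4=C(O[Si](C)(C)C(C)(C)C)C(OC)=C(OC)C(=O)C4)c(OC)c3)c(OC)c2)c(OC)c1 | intermediate
24 | 4-(tert-butyldimethylsilyloxy)-2,3-dimethoxy-5-(ArO)phenol (ABCDE pentamer) | COc1cc(OC)c(Oc2cc(OC)c(Oc3cc(OC)c(OC)c(OC)c3Oc3cc(OC)c(Oc4cc(O)c(OC)c(OC)c4O[Si](C)(C)C(C)(C)C)c(OC)c3)c(OC)c2)c(OC)c1 | intermediate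
25 | 1-(ArO)-2-(tert-butyldimethylsilyloxy)-3,4,5-trimethoxybenzene | COc1cc(OC)c(Oc2cc(OC)c(Oc3cc(OC)c(OC)c(OC)c3Oc3cc(OC)c(Oc4cc(OC)c(OC)c(OC)c4O[Si](C)(C)C(C)(C)C)c(OC)c3)c(OC)c2)c(OC)c1 | intermediate
26 | 6-(ArO)-2,3,4-trimethoxyphenol (ABCDE phenol) | COc1cc(OC)c(Oc2cc(OC)c(Oc3cc(OC)c(OC)c(OC)c3Oc3cc(OC)c(Oc4cc(OC)c(OC)c(OC)c4O)c(OC)c3)c(OC)c2)c(OC)c1 | intermediate
27 | 4-bromo-2,6-dimethoxyphenol | COc1cc(Br)cc(OC)c1O | starting material
28 | (3,4,5-trimethoxyphenyl)boronic acid | COc1cc(B(O)O)cc(OC)c1OC | starting material
29 | 5-(4-bromo-2,6-dimethoxyphenoxy)-1,2,3-trimethoxybenzene (FG bromide) | COc1cc(Br)cc(OC)c1Oc1cc(OC)c(OC)c(OC)c1 | intermediate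
30 | octadeca-O-methyl ether of the target | COc1cc(OC)c(Oc2cc(OC)c(Oc3cc(OC)c(OC)c(OC)c3Oc3cc(OC)c(Oc4cc(OC)c(OC)c(OC)c4Oc4cc(OC)c(Oc5cc(OC)c(OC)c(OC)c5)c(OC)c4)c(OC)c3)c(OC)c2)c(OC)c1 | intermediate
31 | target heptamer CNP0292517.0 | Oc1cc(O)c(Oc2cc(O)c(Oc3cc(O)c(O)c(O)c3Oc3cc(O)c(Oc4cc(O)c(O)c(O)c4Oc4cc(O)c(Oc5cc(O)c(O)c(O)c5)c(O)c4)c(O)c3)c(O)c2)c(O)c1 | target

## Step count and uncertain steps

Total: 18 steps. Longest linear sequence: 16 steps (1, 2, 4 to 15, 17, 18, from compounds 1 and 2 to 31). Steps 3 and 16 are side branches.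

**Step 13 (key step).** The most likely failure is diversion of the dienylketene before it closes. The aryloxy group on the internal vinyl carbon and the silyloxy group on the neighbouring carbon crowd the planar s-cis conformation. Slow closure would let ketene dimerisation, trapping by trace water, or re-closure followed by decomposition of the enol ether compete. Fallback: the ring construction is given up and ring E is attached by arylation. It sets out from 13, which would be coupled with 7 under the conditions of step 4 to give the pentamer aldehyde F1. Peracid oxidation to the pentamer aryl formate F2 and methanolysis, as in step 5, would return to the route at 26. This is shorter on paper but makes the three-ortho D–O–E junction by coupling on the tetramer, which the main route avoids.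

**Step 4.** Slow C–O bond formation around three ortho substituents is the likely problem; hydrodebromination of 7 and oxidative loss of phenol 5 would then take over. Fallback: the ortho-carboxylate effect on copper-mediated coupling is used in place of the aldehyde. It sets out from 7, which would be oxidised (NaClO2, NaH2PO4, 2-methylbut-2-ene) to 6-bromo-2,3,4-trimethoxybenzoic acid F3. Coupling of F3 with 5 (Cu powder, K2CO3, pyridine, 120 °C) would give the ABC carboxylic acid F4. Reduction with BH3·THF would give the ABC benzyl alcohol F5, and MnO2 oxidation would come back to the route at 8.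

**Step 10.** Imperfect regiocontrol in the hydrostannylation (tin partly on the terminal carbon) and protodestannylation of the acid-sensitive product on silica are the risks. Fallback: the regiochemistry is set by ionic addition. It sets out from 16, which would take up dry HBr (1 equiv, CH2Cl2, −78 °C) in the Markovnikov sense to give the 1-bromovinyl ether F6. Bromine–lithium exchange with t-BuLi (2 equiv, THF, −100 °C) would give 19, and the route is rejoined at 20 after addition to 18.

**Step 17.** The bromide 29 is electron-rich and unactivated, so slow oxidative addition next to a crowded, oxidisable phenoxide may lead to decomposition of 26. Fallback: the FG half is added ring by ring with the activated bromide. It sets out from 26, which would be coupled with 2 as in step 6 to give the hexamer aldehyde F7. Peracid oxidation to the hexamer aryl formate F8 and methanolysis would give the hexamer phenol F9. Chan–Lam coupling of F9 with 28 under the conditions of step 16 would return to the route at 30.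

**Step 18.** Incomplete cleavage of some of the eighteen methyl ethers and air oxidation of the free polyphenol during isolation are the risks. Fallback: the product is isolated as a stable derivative. It sets out from 30; after BBr3 treatment the crude polyphenol would be acetylated (Ac2O, pyridine) to the octadecaacetate F10, which can be purified on silica. Mild methanolysis (NaOMe cat., degassed MeOH, 0 °C, then acidic resin) would come back to the route at 31.

## Further compounds

F1 | step 13 | 6-(ArO)-2,3,4-trimethoxybenzaldehyde (pentamer aldehyde) | COc1cc(OC)c(Oc2cc(OC)c(Oc3cc(OC)c(OC)c(OC)c3Oc3cc(OC)c(Oc4cc(OC)c(OC)c(OC)c4C=O)c(OC)c3)c(OC)c2)c(OC)c1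
F2 | step 13 | 6-(ArO)-2,3,4-trimethoxyphenyl formate (pentamer aryl formate) | COc1cc(OC)c(Oc2cc(OC)c(Oc3cc(OC)c(OC)c(OC)c3Oc3cc(OC)c(Oc4cc(OC)c(OC)c(OC)c4OC=O)c(OC)c3)c(OC)c2)c(OC)c1
F3 | step 4 | 6-bromo-2,3,4-trimethoxybenzoic acid | COc1cc(Br)c(C(=O)O)c(OC)c1OC
F4 | step 4 | 6-[2,6-dimethoxy-4-(2,4,6-trimethoxyphenoxy)phenoxy]-2,3,4-trimethoxybenzoic acid | COc1cc(OC)c(Oc2cc(OC)c(Oc3cc(OC)c(OC)c(OC)c3C(=O)O)c(OC)c2)c(OC)c1
F5 | step 4 | {6-[2,6-dimethoxy-4-(2,4,6-trimethoxyphenoxy)phenoxy]-2,3,4-trimethoxyphenyl}methanol | COc1cc(OC)c(Oc2cc(OC)c(Oc3cc(OC)c(OC)c(OC)c3CO)c(OC)c2)c(OC)c1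
F6 | step 10 | 1-bromovinyl ether ArO–C(Br)=CH2 | COc1cc(OC)c(Oc2cc(OC)c(Oc3cc(OC)c(OC)c(OC)c3Oc3cc(OC)c(OC(Br)=C)c(OC)c3)c(OC)c2)c(OC)c1
F7 | step 17 | hexamer aldehyde (ring F as 2,6-dimethoxybenzaldehyde bound through C4 to the ring E C2 oxygen) | COc1cc(OC)c(Oc2cc(OC)c(Oc3cc(OC)c(OC)c(OC)c3Oc3cc(OC)c(Oc4cc(OC)c(OC)c(OC)c4Oc4cc(OC)c(C=O)c(OC)c4)c(OC)c3)c(OC)c2)c(OC)c1
F8 | step 17 | hexamer aryl formate | COc1cc(OC)c(Oc2cc(OC)c(Oc3cc(OC)c(OC)c(OC)c3Oc3cc(OC)c(Oc4cc(OC)c(OC)c(OC)c4Oc4cc(OC)c(OC=O)c(OC)c4)c(OC)c3)c(OC)c2)c(OC)c1
F9 | step 17 | hexamer phenol (free hydroxyl on ring F C4) | COc1cc(OC)c(Oc2cc(OC)c(Oc3cc(OC)c(OC)c(OC)c3Oc3cc(OC)c(Oc4cc(OC)c(OC)c(OC)c4Oc4cc(OC)c(O)c(OC)c4)c(OC)c3)c(OC)c2)c(OC)c1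
F10 | step 18 | octadecaacetate of the target | CC(=O)Oc1cc(OC(C)=O)c(Oc2cc(OC(C)=O)c(Oc3cc(OC(C)=O)c(OC(C)=O)c(OC(C)=O)c3Oc3cc(OC(C)=O)c(Oc4cc(OC(C)=O)c(OC(C)=O)c(OC(C)=O)c4Oc4cc(OC(C)=O)c(Oc5cc(OC(C)=O)c(OC(C)=O)c(OC(C)=O)c5)c(OC(C)=O)c4)c(OC(C)=O)c3)c(OC(C)=O)c2)c(OC(C)=O)c1
A1 | alternative 1 | (η5-cyclopentadienyl)ruthenium hexafluorophosphate complex of the permethylated heptamer, bound through ring D | COc1cc(OC)c(Oc2cc(OC)c(Oc3cc(OC)c(OC)c(OC)c3Oc3cc(OC)c(Oc4cc(OC)c(OC)c(OC)c4Oc4cc(OC)c(Oc5cc(OC)c(OC)c(OC)c5)c(OC)c4)c(OC)c3)c(OC)c2)c(OC)c1.[cH-]1cccc1.[Ru+2].F[P-](F)(F)(F)(F)F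
A2 | alternative 1 | (η5-cyclopentadienyl)(η6-2,5-dichloro-1,3-dimethoxybenzene)ruthenium hexafluorophosphate | COc1cc(Cl)cc(OC)c1Cl.[cH-]1cccc1.[Ru+2].F[P-](F)(F)(F)(F)F
A3 | alternative 1 | 2-[3,5-dimethoxy-4-(3,4,5-trimethoxyphenoxy)phenoxy]-3,4,5-trimethoxyphenol (EFG phenol) | COc1cc(O)c(Oc2cc(OC)c(Oc3cc(OC)c(OC)c(OC)c3)c(OC)c2)c(OC)c1OC
A4 | alternative 2 | heptamer with ring D as dimethyl 2,6-dicarboxylate and free 3,5-diol, other rings permethylated | COC(=O)c1c(O)c(Oc2cc(OC)c(OC)c(OC)c2Oc2cc(OC)c(Oc3cc(OC)c(OC)c(OC)c3)c(OC)c2)c(O)c(C(=O)OC)c1Oc1c(OC)c(OC)c(OC)cc1Oc1c(OC)cc(Oc2c(OC)cc(OC)cc2OC)cc1OC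
A5 | alternative 2 | dimethyl (E)-3-(ABC aryloxy)pent-2-enedioate | COC(=O)/C=C(\CC(=O)OC)Oc1c(OC)c(OC)c(OC)cc1Oc1c(OC)cc(Oc2c(OC)cc(OC)cc2OC)cc1OC
A6 | alternative 2 | dimethyl 2-(EFG aryloxy)malonate | COC(=O)C(Oc1cc(OC)c(OC)c(OC)c1Oc1cc(OC)c(Oc2cc(OC)c(OC)c(OC)c2)c(OC)c1)C(=O)OC
A7 | alternative 3 | heptamer with ring A as free triol, rings B to G permethylated | Oc1cc(O)c(Oc2cc(OC)c(Oc3cc(OC)c(OC)c(OC)c3Oc3cc(OC)c(Oc4cc(OC)c(OC)c(OC)c4Oc4cc(OC)c(Oc5cc(OC)c(OC)c(OC)c5)c(OC)c4)c(OC)c3)c(OC)c2)c(O)c1
A8 | alternative 3 | racemic methyl 4-(BCDEFG hexamer aryloxy)-3,5-dioxohexanoate | COC(=O)CC(=O)C(Oc1cc(OC)c(Oc2cc(OC)c(OC)c(OC)c2Oc2cc(OC)c(Oc3cc(OC)c(OC)c(OC)c3Oc3cc(OC)c(Oc4cc(OC)c(OC)c(OC)c4)c(OC)c3)c(OC)c2)c(OC)c1)C(C)=O
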